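(All runs were computed for substances that don't exist; noise was put on by code.)

- The elm run held 50.0 mM of starting material and 80.0 mM of coupling partner, and at 37 min it showed 32.7 mM of target, so subtraction seemed to leave 17.3 mM and 47.3 mM.
- Yet the rise in elm dropped from 2.35 mM min⁻¹ over the first interval to 0.129 mM min⁻¹ over the last, a fall by a factor of 18.2, while the product of those amounts fell by a factor of 4.89, so the rate fell faster than the product.

| setting | ash | alder | elm | oak | cedar |
|---|---|---|---|---|---|
| starting material | 50.0 mM | 30.0 mM | 50.0 mM | 25.0 mM | 11.0 mM |
| coupling partner | 40.0 mM | 20.0 mM | 80.0 mM | 40.0 mM | 40.0 mM |
| time |  |  |  |  | 37 min |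

| run | time / min | [target] / mM |
|---|---|---|
| ash run | 7.4 | 9.7 |
| ash run | 15 | 16.0 |
| ash run | 22 | 18.8 |
| ash run | 30 | 20.7 |
| ash run | 37 | 22.1 |
| alder run | 7.4 | 3.1 |
| alder run | 15 | 5.9 |
| alder run | 22 | 7.8 |
| alder run | 30 | 8.8 |
| alder run | 37 | 9.1 |
| elm run | 7.4 | 17.4 |
| elm run | 15 | 27.0 |
| elm run | 22 | 30.1 |
| elm run | 30 | 31.8 |
| elm run | 37 | 32.7 |
| oak run | 7.4 | 6.7 |
| oak run | 15 | 9.9 |
| oak run | 22 | 11.2 |
| oak run | 30 | 12.2 |
| oak run | 37 | 12.5 |

(each reading ± 0.3 mM)

- order of the initial rate in [coupling partner], near the charge of the ash run, the rate being that where two percent of its starting material are target
- order of the initial rate in [starting material], near the charge of the ash run, the rate being that where two percent of its starting material are target (one fixed amount of target, the same in the runs compared)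
- target in the cedar run at 37 min, as a share of the starting material charged

- Overall: starting material + coupling partner -> target.
- Constant volume, constant temperature.
- The analysis sees a species whether free or bound.
- "The second partner" is coupling partner.
- An order is taken over about fifteen percent of the charge, up and down.

- I supposed that starting material had a second exit, first order in it and needing no partner; target made per starting material lost by that exit then equals [coupling partner] over a constant, and integrating gives: starting material lost by that exit = constant × ln(partner charged / partner left).
- Treating elm as finished at its last reading, so that charge minus target was the loss, I read that constant as 32.9 mM; I called it the branch concentration, the [coupling partner] at which both exits take starting material equally fast, a selectivity factor with a unit.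
- Treated the same way, the last readings of oak, ash and alder gave 33.4 mM, 34.7 mM and 34.4 mM, though partner charges ran from 20.0 mM to 80.0 mM.
- Taking cedar as finished at 37 min, I first set its share at charged partner over charged partner plus the branch concentration, 54.9%; that consumes enough partner to make the mean [coupling partner] 37.0 mM, and the second pass gave my figure, 52.9%.
- I reckoned no orders of my own.
- The forecast gave 1.15 in coupling partner, 0.55 in starting material and 57% for cedar, judging that “this looks like a reversible coupling”; my cedar share lay lower.
- The flask gave 0.99, 0.63 and 53.4%, so the forecast's order in coupling partner stood too high, while its other two figures held within their margins.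

    starting material + coupling partner ⇌ intermediate, settled at all times (5.070 L mol⁻¹)
    starting material + coupling partner → target (2.388 L mol⁻¹ min⁻¹)
    2 starting material ⇌ idle substrate dimer, settled at all times (29.80 L mol⁻¹)
    starting material → decomposed substrate (0.07380 min⁻¹)

- With the decomposition of starting material to decomposed substrate taken away, cedar gave 88.3% instead of 53.4% at 37 min, so that step was the main reason for cedar's shortfall from its charge. In cedar, the 5.88 mM of target plus the loss reckoned from the branch concentration came to 11.1 mM against 11.0 mM charged. Oak's target reached 12.5 mM, half of its charge, at 37.4 min, and with elm's branch concentration, target plus reckoned loss there came to 24.8 mM of its 25.0 mM.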